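## The problem

Compound 24 is an isoflavan: a chroman in which ring A is fused to the pyran ring C through C4a and C8a, with a 2,3,4,5-tetramethoxyphenyl group (ring B) at C3. Ring A carries three neighbouring oxygens that are all different: the ring ether O1 on C8a, a methyl ether on C8 and the only free phenol on C7. A route through an aromatic ring A would have to tell these three apart and attach C4 at C4a rather than at C6. C3 is the only stereocentre; with no neighbour to relay from, its S configuration must come from an auxiliary or a catalyst, and it should not sit next to a carbonyl group late in the route. Both arenes are very electron-rich: ring B has one open position (C6') that invites electrophiles, five aryl methyl ethers must survive, and the product phenol is easily oxidised. The enabling feature is that C8a, C8 and C7 carry O1, OMe and OH in exactly the pattern of the cyclic enol ether of a 2-methoxycyclohexane-1,3-dione. In addition, the chain O1–C2–C3–C4–C4a–C8a is the ring of a δ-valerolactone whose carbonyl carbon is C8a and whose C5 is the stereocentre. Ring A can therefore be grown on a chiral lactone from a four-carbon enone (C5–C6–C7–C8) and aromatised last, so the C7 oxygen appears as the free phenol without a protecting group.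

## Retrosynthesis

**24 ⇒ 20 (no skeletal bond cut; two hydrogens added across C5–C6).** The phenol 24 is the enol form of dienone 23, and 23 is the dehydro form of vinylogous ester 20. Keeping ring A aromatic instead would need a protected 2-methoxyresorcinol and regiocontrolled C- and O-alkylation. In 20 the three oxygens are already distinguished by oxidation level: O1 as enol ether, the C8 methyl ether, and the C7 carbonyl that becomes the phenol. The forward reaction has to dehydrogenate C5–C6 only. Kinetic enolisation at C6, selenenylation to 21 and selenoxide elimination do this, and the uncontrolled C4a centre disappears.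

**20 ⇒ 13 + 17 (C4a–C5 and C8–C8a cut; O1–C8a opened and re-formed).** The neighbouring cut at C4–C4a would mean alkylating a 2-methoxy-1,3-dione with a chiral three-carbon electrophile, with O- versus C-alkylation to control and a separate pyran closure. A cut at C3–C1' would need an asymmetric arylation next to a hindered ring. The Michael–Claisen cut uses the lactone carbonyl of 13 twice, as acyl donor for ring A and as the source of O1. The precursors are a monocyclic lactone 13 with one stereocentre and the achiral enone 17. The forward reaction needs conjugate addition of the lactone enolate, enolate equilibration to the methoxy-bearing carbon, a ring-size-controlled Claisen closure and acid reclosure of the pyran.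

**13 ⇒ 11 ⇒ 10 (lactone acyl C–O bond; then the auxiliary).** Opening the lactone gives hydroxy ester 11, whose primary alcohol comes from reductive removal of the oxazolidinone of 10. A tert-butyl ester is chosen because it resists LiBH4 and then leaves under the same acid that closes the ring. Nothing here touches the stereocentre.

**10 ⇒ 8 + 9 (bond between the future C3 and C4).** Conjugate addition of the enolate of imide 8 to tert-butyl acrylate 9 delivers the three-carbon arm at the correct oxidation level. Alkylation with a 3-halopropanoate would suffer elimination to acrylate, and allylation would need later oxidation-state adjustment. The forward reaction must be face-selective, which the chelated enolate of the benzyl oxazolidinone provides.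

**8 ⇒ 5 + 6, and 5 ⇒ 3 ⇒ 1 + 2 (N-acyl bond; aryl–CH2 bond).** Arene 1 already holds all four methoxy groups, and its two ring hydrogens are equivalent and ortho to a methoxy group. Directed lithiation and opening of oxirane 2 therefore give alcohol 3 as one regioisomer, and oxidation gives acid 5. Friedel–Crafts acylation of 1 is avoided because strong Lewis acids cleave the methoxy group ortho to the new carbonyl. Formylation followed by homologation would be longer.

**17 ⇒ 15 + 16, and 15 ⇒ 14 (carbonyl–vinyl bond).** The Weinreb amide 15 of methoxyacetyl chloride 14 accepts one equivalent of vinylmagnesium bromide 16 and stops at the ketone.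

## Roads not taken

**Alternative 1:** The cut is through C3–C1' and the C4–O bond of a pterocarpan, which is opened reductively afterwards. In the forward key step, chromene A3 and the symmetrical quinone A2 combine in a formal [3+2] addition. The promoter is a chiral complex of tetravalent titanium made from TiCl4, Ti(OiPr)4 and a TADDOL diol, and the product is cis-pterocarpan A1.

- Merits: the route is highly convergent, both arenes are aromatic from the start, and C3 is set in the C–C bond-forming event. The quinone carbonyls supply the 2' and 5' oxygens of ring B without regiochemical ambiguity. Hydrogenolysis of the benzylic C–O bond, double O-methylation and desilylation would finish the synthesis.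
- Weak points: the chiral titanium reagent is needed in stoichiometric amount. The enantioselectivity, and the partition between [3+2] and [2+2] adducts, depend closely on the substitution of both partners. A3 is an acid-sensitive, polymerisable enol-ether-like alkene. The hydroquinone-type phenol of A1 is air-sensitive. The aryl silyl ether must hold while two phenols are methylated under basic conditions.
- Comparison: this road is probably one or two steps shorter and more convergent than the chosen plan. Against that, the chosen plan sets a stereocentre fixed by a covalently bound auxiliary, whose diastereomers (10) can be separated, and it needs no protecting group on the ring A phenol.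

**Alternative 2:** The cut is through C3–C4 and the O1–C2 acyl bond of a dihydrocoumarin, whose C2 carbonyl is reduced to CH2 later. In the forward key step, sulfone A5 releases an ortho-quinone methide with Cs2CO3. The activated ester A6 (made from acid 5) forms a chiral isothiourea-bound enolate that adds to it and lactonises to A4.

- Merits: the chirality is catalytic, the route is convergent, both arenes are pre-formed, and it shares acid 5 with the chosen route.
- Weak points: the methide carbon is unsubstituted here, and such a parent quinone methide is short-lived and oligomerises readily. The only stereocentre of A4 is benzylic and α to the lactone carbonyl, so it can epimerise under the carbonate and nucleophilic catalyst, with no second centre to bias it. Removing the C2 oxygen costs a reduction to the diol, a ring reclosure and a debenzylation.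
- Comparison: catalytic asymmetric induction and a comparable step count are real advantages over a stoichiometric auxiliary. The chosen plan offers a centre that is not enolisable once the auxiliary is removed, and no phenol protecting group.

**Alternative 3:** The cut dissects ring B, forming C1'–C2' last. In the forward key step, alkyne A9 is added as its acetylide to a dialkyl squarate to give cyclobutenone A8. Heating opens A8 to an alkynyl vinylketene, which closes to quinone A7. Reduction, double methylation and debenzylation follow.

- Merits: a fully oxygenated ring is assembled with complete regiocontrol under neutral thermal conditions.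
- Weak points: this solves a problem the target does not pose, since ring B is available intact as 1. The stereocentre is not addressed, so A9 must be made enantiopure beforehand, probably through an easily racemised α-branched aldehyde. Five-membered ring closure competes with quinone formation.
- Comparison: this road is the most regiochemically elegant for ring B. It is clearly longer, and the chosen plan both sets the stereocentre and builds the skeleton with fewer steps.

Key step: step 9

Assumption: aryllithium, metal enolate and magnesium chelate species are treated as salt forms of numbered compounds; neutral covalent intermediates that react on within the same operation are numbered.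

## Route

Step 1
Reactants: 1 1,2,3,4-tetramethoxybenzene; 2 oxirane
Product: 3 2-(2,3,4,5-tetramethoxyphenyl)ethan-1-ol
Conditions: n-BuLi, TMEDA, THF, 0 °C; then 2, −78 → 23 °C; H2O
Reagents that add atoms: none
Why: Directed ortho-metalation; both ring hydrogens of 1 are equivalent and ortho to a methoxy group, so one aryllithium forms and opens oxirane by SN2 attack to give the 2-arylethanol.

Step 2
Reactants: 3 2-(2,3,4,5-tetramethoxyphenyl)ethan-1-ol
Product: 5 (2,3,4,5-tetramethoxyphenyl)acetic acid, via arylacetaldehyde 4 (not isolated)
Conditions: TEMPO (cat.), NaClO2, NaOCl (cat.), MeCN, phosphate buffer (pH 6.7), 35 °C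
Reagents that add atoms: sodium chlorite, [Na+].[O-]Cl=O
Why: TEMPO-catalysed oxidation of a primary alcohol with NaClO2 as terminal oxidant runs through aldehyde 4 to the acid; the low standing concentration of hypochlorite should spare the electron-rich ring from chlorination.

Step 3
Reactants: 5 (2,3,4,5-tetramethoxyphenyl)acetic acid; 6 (4S)-4-benzyl-1,3-oxazolidin-2-one
Product: 8 (4S)-4-benzyl-3-[(2,3,4,5-tetramethoxyphenyl)acetyl]-1,3-oxazolidin-2-one, via mixed pivalic anhydride 7 (not isolated)
Conditions: tBuCOCl, Et3N, THF, −20 °C; then 6, LiCl, −20 → 23 °C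
Reagents that add atoms: pivaloyl chloride, CC(C)(C)C(Cl)=O (its atoms are held only in intermediate 7)
Why: Mixed-anhydride N-acylation of the oxazolidinone auxiliary under LiCl/Et3N; the hindered pivaloyl carbonyl directs attack to the arylacetyl carbonyl.

Step 4
Reactants: 8 (4S)-4-benzyl-3-[(2,3,4,5-tetramethoxyphenyl)acetyl]-1,3-oxazolidin-2-one; 9 tert-butyl acrylate
Product: 10 tert-butyl (4S)-5-[(4S)-4-benzyl-2-oxo-1,3-oxazolidin-3-yl]-5-oxo-4-(2,3,4,5-tetramethoxyphenyl)pentanoate
Conditions: TiCl4, Ti(OiPr)4 (3:1), iPr2NEt, CH2Cl2, 0 °C; then 9, 0 °C
Reagents that add atoms: none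
Why: Evans asymmetric Michael addition of a chlorotitanium enolate; soft enolisation gives the chelated Z-enolate and the acrylate adds to the face opposite the benzyl group, which sets the new centre (the future C3) as S, in the same facial sense as auxiliary-controlled alkylation.

Step 5
Reactants: 10 tert-butyl (4S)-5-[(4S)-4-benzyl-2-oxo-1,3-oxazolidin-3-yl]-5-oxo-4-(2,3,4,5-tetramethoxyphenyl)pentanoate
Product: 11 tert-butyl (4S)-5-hydroxy-4-(2,3,4,5-tetramethoxyphenyl)pentanoate
Conditions: LiBH4, H2O (1 equiv), Et2O, 0 °C
Reagents that add atoms: none
Why: Reductive cleavage of the N-acyl oxazolidinone; the imide carbonyl is far more electrophilic than the tert-butyl ester, which should survive at 0 °C, and the auxiliary 6 is recovered; the stereocentre is not touched.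

Step 6
Reactants: 11 tert-butyl (4S)-5-hydroxy-4-(2,3,4,5-tetramethoxyphenyl)pentanoate
Product: 13 (5S)-5-(2,3,4,5-tetramethoxyphenyl)tetrahydro-2H-pyran-2-one, via hydroxy acid 12 (not isolated)
Conditions: TsOH·H2O (cat.), PhMe, 80 °C
Reagents that add atoms: none
Why: Acid-catalysed loss of isobutene from the tert-butyl ester and lactonisation of hydroxy acid 12 to the six-membered ring; at 80 °C the isobutene leaves as a gas, which limits tert-butylation of ring B, and C5 of the lactone is not enolisable.

Step 7
Reactants: 14 methoxyacetyl chloride
Product: 15 N,2-dimethoxy-N-methylacetamide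
Conditions: MeNH(OMe)·HCl, pyridine, CH2Cl2, 0 → 23 °C
Reagents that add atoms: N,O-dimethylhydroxylamine hydrochloride, CNOC.Cl
Why: Acylation of the amine by an acid chloride to give the Weinreb amide.

Step 8
Reactants: 15 N,2-dimethoxy-N-methylacetamide; 16 vinylmagnesium bromide
Product: 17 1-methoxybut-3-en-2-one
Conditions: THF, −78 → 0 °C; then poured into 2 M HCl, 0 °C; kept cold over BHT and used as a solution
Reagents that add atoms: none
Why: Weinreb ketone synthesis; the chelated tetrahedral magnesium adduct prevents over-addition, and the inverse acid quench protonates the released N,O-dimethylhydroxylamine before it can add to the vinyl ketone.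

Step 9
Reactants: 13 (5S)-5-(2,3,4,5-tetramethoxyphenyl)tetrahydro-2H-pyran-2-one; 17 1-methoxybut-3-en-2-one
Product: 20 (3S)-8-methoxy-3-(2,3,4,5-tetramethoxyphenyl)-2,3,4,4a,5,6-hexahydro-7H-chromen-7-one (C4a epimers), via keto lactone 18 (not isolated), via hydroxy dione 19 (not isolated)
Conditions: LiN(iPr)2, THF, −78 °C; 17 (slow addition), −78 °C; KOtBu, tBuOH, −78 → 23 °C; 2 M HCl; then TsOH·H2O (cat.), PhMe, 60 °C
Reagents that add atoms: none
Why: The lithium enolate of 13 adds to the unsubstituted β-carbon of 17 (Michael addition, C4a–C5) to give keto lactone 18 as its C6 enolate. KOtBu/tBuOH then moves the enolate to the methoxy-bearing carbon C8, which attacks the lactone carbonyl in a 6-(enolendo)-exo-trig Claisen (Dieckmann-type) closure (C8–C8a, ring A) and expels the O1 alkoxide. The doubly stabilised 2-methoxy-1,3-dione enolate of 19 is the thermodynamic sink, and it should also draw any reversible 1,2-adduct back through retro-aldol cleavage. On acidification the primary hydroxyl adds to the nearer carbonyl C8a (6-exo-trig hemiketal) and dehydration gives the conjugated enol ether, which re-forms ring C (O1–C8a) as vinylogous ester 20. The closest known reaction type is the consecutive Michael–Claisen annulation of ester enolates with vinyl ketones to cyclohexane-1,3-diones, combined with C-acylation of a ketone enolate by a lactone. The step needs attack from C8 rather than C6 and reclosure on C8a rather than C7; ring size secures both, since the alternatives would give a four-membered and an eight-membered ring. No lasting stereocentre is made: C4a forms as a mixture and vanishes on aromatisation, and C3, γ to the lactone carbonyl, cannot be enolised.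

Step 10
Reactants: 20 (3S)-8-methoxy-3-(2,3,4,5-tetramethoxyphenyl)-2,3,4,4a,5,6-hexahydro-7H-chromen-7-one
Product: 21 (3S)-8-methoxy-6-(phenylselanyl)-3-(2,3,4,5-tetramethoxyphenyl)-2,3,4,4a,5,6-hexahydro-7H-chromen-7-one (C4a and C6 epimers)
Conditions: LiN(iPr)2, THF, −78 °C; then PhSeBr, −78 °C
Reagents that add atoms: benzeneselenenyl bromide, Br[Se]c1ccccc1
Why: Kinetic deprotonation of a 3-alkoxycyclohexenone occurs at the α' carbon (C6), and the enolate is trapped by PhSeBr (α-selenenylation of a ketone enolate); the other α carbon, C8, is fully substituted.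

Step 11
Reactants: 21 (3S)-8-methoxy-6-(phenylselanyl)-3-(2,3,4,5-tetramethoxyphenyl)-2,3,4,4a,5,6-hexahydro-7H-chromen-7-one
Product: 24 (3S)-8-methoxy-3-(2,3,4,5-tetramethoxyphenyl)-3,4-dihydro-2H-chromen-7-ol, via selenoxide 22 (not isolated), via dienone 23 (not isolated)
Conditions: mCPBA (1.0 equiv), CH2Cl2, −78 °C; then iPr2NH, −78 → 23 °C
Reagents that add atoms: 3-chloroperoxybenzoic acid, OOC(=O)c1cccc(Cl)c1 (its oxygen is held only in intermediate 22)
Why: Selenide oxidation and syn-elimination of selenoxide 22 towards the only β-hydrogens (C5) gives cross-conjugated dienone 23, the keto tautomer of the phenol, which aromatises by proton shift from C4a; one equivalent of peracid at low temperature and an amine buffer should protect the electron-rich rings and the new phenol.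

## Compound list

1 | 1,2,3,4-tetramethoxybenzene | COc1ccc(OC)c(OC)c1OC | starting material
2 | oxirane | C1CO1 | starting material
3 | 2-(2,3,4,5-tetramethoxyphenyl)ethan-1-ol | OCCc1cc(OC)c(OC)c(OC)c1OC | intermediate
4 | (2,3,4,5-tetramethoxyphenyl)acetaldehyde | O=CCc1cc(OC)c(OC)c(OC)c1OC | intermediate (not isolated)
5 | (2,3,4,5-tetramethoxyphenyl)acetic acid | OC(=O)Cc1cc(OC)c(OC)c(OC)c1OC | intermediate
6 | (4S)-4-benzyl-1,3-oxazolidin-2-one | O=C1N[C@@H](Cc2ccccc2)CO1 | starting material
7 | 2,2-dimethylpropanoic (2,3,4,5-tetramethoxyphenyl)acetic anhydride | CC(C)(C)C(=O)OC(=O)Cc1cc(OC)c(OC)c(OC)c1OC | intermediate (not isolated)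
8 | (4S)-4-benzyl-3-[(2,3,4,5-tetramethoxyphenyl)acetyl]-1,3-oxazolidin-2-one | COc1cc(CC(=O)N2[C@@H](Cc3ccccc3)COC2=O)c(OC)c(OC)c1OC | intermediate
9 | tert-butyl acrylate | C=CC(=O)OC(C)(C)C | starting material
10 | tert-butyl (4S)-5-[(4S)-4-benzyl-2-oxo-1,3-oxazolidin-3-yl]-5-oxo-4-(2,3,4,5-tetramethoxyphenyl)pentanoate | CC(C)(C)OC(=O)CC[C@@H](c1cc(OC)c(OC)c(OC)c1OC)C(=O)N1[C@@H](Cc2ccccc2)COC1=O | intermediate
11 | tert-butyl (4S)-5-hydroxy-4-(2,3,4,5-tetramethoxyphenyl)pentanoate | CC(C)(C)OC(=O)CC[C@@H](c1cc(OC)c(OC)c(OC)c1OC)CO | intermediate
12 | (4S)-5-hydroxy-4-(2,3,4,5-tetramethoxyphenyl)pentanoic acid | OC(=O)CC[C@@H](c1cc(OC)c(OC)c(OC)c1OC)CO | intermediate (not isolated)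
13 | (5S)-5-(2,3,4,5-tetramethoxyphenyl)tetrahydro-2H-pyran-2-one | O=C1CC[C@@H](c2cc(OC)c(OC)c(OC)c2OC)CO1 | intermediate
14 | methoxyacetyl chloride | COCC(Cl)=O | starting material
15 | N,2-dimethoxy-N-methylacetamide | COCC(=O)N(C)OC | intermediate
16 | vinylmagnesium bromide | C=C[Mg]Br | starting material
17 | 1-methoxybut-3-en-2-one | COCC(=O)C=C | intermediate
18 | (5S)-3-(4-methoxy-3-oxobutyl)-5-(2,3,4,5-tetramethoxyphenyl)tetrahydro-2H-pyran-2-one (C3 epimers) | COCC(=O)CCC1C[C@@H](c2cc(OC)c(OC)c(OC)c2OC)COC1=O | intermediate (not isolated)
19 | 4-[(2S)-3-hydroxy-2-(2,3,4,5-tetramethoxyphenyl)propyl]-2-methoxycyclohexane-1,3-dione (C4 epimers, enol tautomers) | COC1C(=O)CCC(C[C@H](CO)c2cc(OC)c(OC)c(OC)c2OC)C1=O | intermediate (not isolated)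
20 | (3S)-8-methoxy-3-(2,3,4,5-tetramethoxyphenyl)-2,3,4,4a,5,6-hexahydro-7H-chromen-7-one (C4a epimers) | O=C1CCC2C[C@@H](c3cc(OC)c(OC)c(OC)c3OC)COC2=C1OC | intermediate
21 | (3S)-8-methoxy-6-(phenylselanyl)-3-(2,3,4,5-tetramethoxyphenyl)-2,3,4,4a,5,6-hexahydro-7H-chromen-7-one (C4a and C6 epimers) | O=C1C([Se]c2ccccc2)CC2C[C@@H](c3cc(OC)c(OC)c(OC)c3OC)COC2=C1OC | intermediate
22 | (3S)-8-methoxy-6-(phenylseleninyl)-3-(2,3,4,5-tetramethoxyphenyl)-2,3,4,4a,5,6-hexahydro-7H-chromen-7-one | O=C1C([Se](=O)c2ccccc2)CC2C[C@@H](c3cc(OC)c(OC)c(OC)c3OC)COC2=C1OC | intermediate (not isolated)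
23 | (3S)-8-methoxy-3-(2,3,4,5-tetramethoxyphenyl)-2,3,4,4a-tetrahydro-7H-chromen-7-one | O=C1C=CC2C[C@@H](c3cc(OC)c(OC)c(OC)c3OC)COC2=C1OC | intermediate (not isolated)
24 | (3S)-8-methoxy-3-(2,3,4,5-tetramethoxyphenyl)-3,4-dihydro-2H-chromen-7-ol | COc1cc([C@H]2COc3c(ccc(O)c3OC)C2)c(OC)c(OC)c1OC | target

## Step count and risks

Total step count: 11. Longest linear sequence: 9 steps (steps 1 to 6, then 9, 10 and 11); steps 7 and 8 form the two-step side branch to enone 17.

**Step 9 (key step).**
- Risk: the lactone enolate may act as a base towards the acidic methoxymethylene group of 17 instead of adding to it. The vinyl ketone may also polymerise by repeated conjugate addition of the product enolate. Either process would consume the enone and return lactone, and the enolate shift to C8 could then be too slow to compete.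
- Fallback, from 13 back to the route at 20: the lactone is converted with LiN(iPr)2 and Me3SiCl into the ketene silyl acetal (3S)-3-(2,3,4,5-tetramethoxyphenyl)-6-(trimethylsilyloxy)-3,4-dihydro-2H-pyran F1. F1 undergoes a Mukaiyama–Michael addition to 17 under TiCl4 in CH2Cl2 at −78 °C, with no basic enolate present, and after aqueous work-up keto lactone 18 is isolated. Treatment of 18 with KOtBu in tBuOH/THF gives 19, and TsOH in toluene closes it to 20.

**Step 10.**
- Risk: loss of regiocontrol in the enolisation (γ-deprotonation at C4a under equilibrating conditions), or double selenenylation through proton exchange between product and enolate.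
- Fallback, from 20 directly to 24: direct aerobic dehydrogenation with Pd(O2CCF3)2 (catalytic), 2-(dimethylamino)pyridine and TsOH under O2 in DMSO at 80 °C. The divalent palladium enolate at C6 undergoes β-hydride elimination from C5, and O2 reoxidises the zerovalent palladium. No new compound is made.

**Step 11.**
- Risk: over-oxidation of the electron-rich phenol as it forms by selenium–oxygen by-products, or a seleno-Pummerer diversion of the α-seleno ketone to a diketone under acidic conditions.
- Fallback, from 20 to 24 by a Saegusa–Ito oxidation: LiN(iPr)2 and Me3SiCl give the silyl dienol ether trimethyl{[(3S)-8-methoxy-3-(2,3,4,5-tetramethoxyphenyl)-3,4,4a,5-tetrahydro-2H-chromen-7-yl]oxy}silane F2. Pd(OAc)2 in MeCN at 23 °C dehydrogenates F2 to dienone 23, which tautomerises to 24.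

**Step 4.**
- Risk: incomplete conversion through Lewis-acid-induced oligomerisation of the acrylate, and erosion of the diastereomer ratio by amine-mediated epimerisation of the acidic α-aryl imide.
- Fallback, from 8 back to the route at 13: the sodium enolate of 8 (NaN(SiMe3)2, THF, −78 °C) is alkylated with allyl bromide on the same face to give (4S)-4-benzyl-3-[(2S)-2-(2,3,4,5-tetramethoxyphenyl)pent-4-enoyl]-1,3-oxazolidin-2-one F3. LiBH4 releases (2S)-2-(2,3,4,5-tetramethoxyphenyl)pent-4-en-1-ol F4. Hydroboration with 9-BBN and oxidative work-up (H2O2, NaOH) give (2S)-2-(2,3,4,5-tetramethoxyphenyl)pentane-1,5-diol F5. TEMPO/PhI(OAc)2 then oxidises the unbranched primary alcohol preferentially, and the lactol that forms is oxidised on to lactone 13.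

**Step 8.**
- Risk: conjugate addition of the released N,O-dimethylhydroxylamine to the vinyl ketone during the quench, together with polymerisation and evaporative loss of the small enone.
- Fallback, from 14 directly to 17: an acyl Stille coupling of 14 with tributyl(vinyl)stannane catalysed by PhCH2PdCl(PPh3)2 in THF gives 17 under neutral, amine-free conditions. No new compound is made.

## Further compounds

F1 | step 9 | (3S)-3-(2,3,4,5-tetramethoxyphenyl)-6-(trimethylsilyloxy)-3,4-dihydro-2H-pyran | C[Si](C)(C)OC1=CC[C@@H](c2cc(OC)c(OC)c(OC)c2OC)CO1
F0 | step 10 | none | none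
F2 | step 11 | trimethyl{[(3S)-8-methoxy-3-(2,3,4,5-tetramethoxyphenyl)-3,4,4a,5-tetrahydro-2H-chromen-7-yl]oxy}silane | C[Si](C)(C)OC1=CCC2C[C@@H](c3cc(OC)c(OC)c(OC)c3OC)COC2=C1OC
F3 | step 4 | (4S)-4-benzyl-3-[(2S)-2-(2,3,4,5-tetramethoxyphenyl)pent-4-enoyl]-1,3-oxazolidin-2-one | C=CC[C@@H](c1cc(OC)c(OC)c(OC)c1OC)C(=O)N1[C@@H](Cc2ccccc2)COC1=O
F4 | step 4 | (2S)-2-(2,3,4,5-tetramethoxyphenyl)pent-4-en-1-ol | C=CC[C@@H](c1cc(OC)c(OC)c(OC)c1OC)CO
F5 | step 4 | (2S)-2-(2,3,4,5-tetramethoxyphenyl)pentane-1,5-diol | OCCC[C@@H](c1cc(OC)c(OC)c(OC)c1OC)CO
F0 | step 8 | none | none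
A1 | alternative 1 | (6aS,11aS)-4,9,10-trimethoxy-3-(triisopropylsilyloxy)pterocarpan-8-ol | Oc1cc2c(c(OC)c1OC)O[C@@H]1c3ccc(O[Si](C(C)C)(C(C)C)C(C)C)c(OC)c3OC[C@H]21
A2 | alternative 1 | 2,3-dimethoxy-1,4-benzoquinone | COC1=C(OC)C(=O)C=CC1=O
A3 | alternative 1 | 8-methoxy-7-(triisopropylsilyloxy)-2H-chromene | COc1c(O[Si](C(C)C)(C(C)C)C(C)C)ccc2C=CCOc12
A4 | alternative 2 | (S)-7-benzyloxy-8-methoxy-3-(2,3,4,5-tetramethoxyphenyl)chroman-2-one | O=C1Oc2c(OC)c(OCc3ccccc3)ccc2C[C@H]1c1cc(OC)c(OC)c(OC)c1OC
A5 | alternative 2 | 3-(benzyloxy)-2-methoxy-6-[(4-methylbenzenesulfonyl)methyl]phenol | Cc1ccc(cc1)S(=O)(=O)Cc1ccc(OCc2ccccc2)c(OC)c1O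
A6 | alternative 2 | 4-nitrophenyl (2,3,4,5-tetramethoxyphenyl)acetate | COc1cc(CC(=O)Oc2ccc(cc2)[N+](=O)[O-])c(OC)c(OC)c1OC
A7 | alternative 3 | 2-[(3S)-7-benzyloxy-8-methoxychroman-3-yl]-5,6-dimethoxy-1,4-benzoquinone | COC1=C(OC)C(=O)C([C@H]2COc3c(ccc(OCc4ccccc4)c3OC)C2)=CC1=O
A8 | alternative 3 | 4-{[(3S)-7-(benzyloxy)-8-methoxychroman-3-yl]ethynyl}-4-hydroxy-2,3-dimethoxycyclobut-2-en-1-one | COC1=C(OC)C(O)(C#C[C@H]2COc3c(ccc(OCc4ccccc4)c3OC)C2)C1=O
A9 | alternative 3 | (3S)-7-(benzyloxy)-3-ethynyl-8-methoxychromane | C#C[C@H]1COc2c(ccc(OCc3ccccc3)c2OC)C1
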